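Late times show what a closed flask is heading for, so the earlier runs are read from their end.

| flask | starting material | catalyst | remark | time |
|---|---|---|---|---|
| zeta | 1.5 M | 1.3 mM | run made earlier |  |
| alpha | 1 M | 1.3 mM | run made earlier |  |
| beta | 2.2 M | 1.3 mM | run made earlier |  |
| delta | 1.5 M | 2.6 mM | run made earlier |  |
| midnight | 1.5 M | 1.3 mM | one stirred flow tank at steady state, fed with the mixture as stated, mean residence time 30 min |  |
| autumn | 1.5 M | 1.3 mM | everything together in a closed stirred flask, run for 30 min | 30 min |
| summer | 1.5 M (fed, over 24.0 min) | 1.3 mM | a stirred flask in which starting material is dosed at a steady rate over 24.0 min without added volume, worked up at 30 min | 30 min |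

| run | time / min | intermediate / % | target / % |
|---|---|---|---|
| zeta | 5.00 | 33.4 | 35.4 |
| zeta | 10.0 | 41.7 | 37.8 |
| zeta | 15.0 | 46.5 | 39.0 |
| zeta | 20.0 | 51.8 | 38.0 |
| alpha | 10.0 | 45.2 | 38.0 |
| alpha | 20.0 | 55.5 | 36.9 |
| alpha | 25.0 | 60.6 | 36.8 |
| alpha | 40.0 | 62.1 | 37.0 |
| beta | 10.0 | 36.7 | 40.5 |
| beta | 20.0 | 48.8 | 37.4 |
| beta | 25.0 | 51.7 | 36.9 |
| beta | 40.0 | 57.8 | 38.3 |
| delta | 10.0 | 41.8 | 38.5 |
| delta | 20.0 | 50.7 | 37.8 |
| delta | 25.0 | 54.2 | 35.7 |
| delta | 40.0 | 57.6 | 35.9 |

(standard deviation of a reading: 1 percentage point)

- the stated concentrations are those of everything mixed, before any reaction; amounts are the same in each set-up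
- the feed brings no volume worth counting
- the earlier runs were made in a closed, stirred flask
- a reading or a percentage of target counts all its forms, free or not

- the set-up with the highest amount of intermediate at the outlet or at the end, in percent of the starting material put in ("none" if the first two lie within 2 percentage points) (midnight / autumn / summer / none)
- amount of intermediate at the outlet or at the end, in percent of the starting material put in, midnight
- amount of intermediate at the outlet or at the end, in percent of the starting material put in, autumn
- amount of intermediate at the outlet or at the end, in percent of the starting material put in, summer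

Late in the alpha run, intermediate and target together read 99.1% of the charge, so little else stands at the end. But the zeta run has not reached that state. Its target reads 35.4% at 5.00 min and 38.0% at 20.0 min, so target barely moves, and intermediate is what remains once target and a gap are taken off.

The gap is the share of the charge read as neither intermediate nor target. In the zeta run it falls from 31.2% to 10.2% between those readings. So the gap has a time constant, here called the gap time, in the usual term a relaxation time: 13.4 min as a reading.

The reckoning here carries the gap on to 30 min, where it reaches 4.84%. So autumn should hold 57.2% intermediate. Summer's last portion ages 6.00 min, and the tank's outflow contains fresh feed, so the pick here is autumn.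

The forecast gives 47% for midnight, 56% for autumn and 50% for summer, and picks autumn: “The mechanism behind the target plateau is unclear, so this is an empirical reading.” Its autumn figure stands slightly below the reckoning here.

The flasks give 35.0% for midnight, 57.5% for autumn and 42.4% for summer, so autumn is best.

    starting material → intermediate (k = 0.00660 s⁻¹)
    catalyst + intermediate ⇌ catalyst + target (K = 0.548, k = 4.54 L mol⁻¹ s⁻¹)
    starting material + target ⇌ idle adduct, settled at all times (K = 13.1 L mol⁻¹)

Autumn's gap comes to 5.84%, against the reckoned 4.84%. A stirred tank divides a first-order gap by one plus the ratio of its residence time, here 30 min, to the gap time. So midnight's gap is reckoned at 30.9%, which with target at 38.0% leaves 31.1% intermediate, against 35.0%. The main reason that autumn holds intermediate at all is the backward run from catalyst + target to catalyst + intermediate: without that backward run, autumn gives 1.10% intermediate.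

The numbers in the tables are simulated for an exercise, noise included.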